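**Retrosynthetic overview**

1. The two esters are cut first (C1 acetate, C4 4-methoxybenzoate, tertiary C3–OH left free), then the isopropyl group is removed from C3, which leaves a trans-fused hydroazulenone with a ring-A ketone.
2. Ring B (seven-membered: C3a, C4, C5, C6, C7, C8, C8a) is opened at its only double bond, C6=C7, by ring-closing olefin metathesis, giving a cyclopentanone (ring A) that carries an allyl group and a 1-hydroxy-3-methylbut-3-enyl arm.
3. Feature that makes this closure possible: the allyl group on the quaternary carbon (future C8a) and the carbinol arm on the neighbouring ring-A methine (future C3a) are vicinal and trans, so their terminal =CH2 carbons (future C7 and C6) are one metathesis event apart and the closure gives the trans-fused bicycle directly.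
4. The diene comes from an anti-selective boron aldol addition of a regio-defined cyclopentanone enolate to 3-methylbut-3-enal; the enolate and the quaternary centre come from two copper-catalysed conjugate additions (allyl, then methyl anti to the silyloxy group) to (S)-4-silyloxycyclopent-2-enone.
5. Ring order: ring A is carried from the starting enone; ring B is closed in step 6 on the aldol adduct, and the bicycle then directs the isopropyl addition.

Key step: step 6

Remark: bicyclic compounds carry azulene locants (ring A: C1, C2, C3, C3a, C8a; ring B: C3a, C4 to C8, C8a); because the senior group fixes the direction of numbering, the ketone and diol intermediates are numbered in the opposite sense to the esters.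

Step 1
Reactants: 1 (S)-4-(tert-butyldimethylsilyloxy)cyclopent-2-en-1-one
Product: 2 (3S,4S)-3-allyl-4-(tert-butyldimethylsilyloxy)-1-(trimethylsilyloxy)cyclopent-1-ene
Conditions: CH2=CHCH2MgBr, CuBr·SMe2 (10 mol %), TMSCl, THF, −78 °C
Reagents that add atoms: allylmagnesium bromide (C=CC[Mg]Br); chlorotrimethylsilane (C[Si](C)(C)Cl)
Why: Copper-catalysed conjugate addition of the allyl Grignard reagent with in situ silyl trapping should give the silyl enol ether, allyl entering anti to the silyloxy group; the new C3 centre is erased in step 2, so its configuration is immaterial.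

Step 2
Reactants: 2 (3S,4S)-3-allyl-4-(tert-butyldimethylsilyloxy)-1-(trimethylsilyloxy)cyclopent-1-ene
Product: 3 (S)-3-allyl-4-(tert-butyldimethylsilyloxy)cyclopent-2-en-1-one
Conditions: Pd(OAc)2 (10 mol %), O2 (1 atm), DMSO, 25 °C
Reagents that add atoms: none
Why: Saegusa–Ito oxidation, in which the palladium enolate formed from the silyl enol ether undergoes β-hydride elimination at the only β-C–H (the allyl-bearing carbon), should give the β-allyl enone without touching the C4 stereocenter.

Step 3
Reactants: 3 (S)-3-allyl-4-(tert-butyldimethylsilyloxy)cyclopent-2-en-1-one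
Product: 4 (3R,4S)-3-allyl-4-(tert-butyldimethylsilyloxy)-3-methyl-1-(trimethylsilyloxy)cyclopent-1-ene
Conditions: MeMgBr, CuBr·SMe2 (10 mol %), TMSCl, DMPU, THF, −78 → −30 °C
Reagents that add atoms: methylmagnesium bromide (C[Mg]Br); chlorotrimethylsilane (C[Si](C)(C)Cl)
Why: TMSCl-accelerated copper-catalysed conjugate addition to the β,β-disubstituted enone should create the quaternary centre with methyl anti to the adjacent silyloxy group (allyl therefore cis to it), and silylation fixes the enolate regiochemistry for step 5.

Step 4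
Reactants: 5 3-methylbut-3-en-1-ol
Product: 6 3-methylbut-3-enal
Conditions: Dess–Martin periodinane, pyridine, CH2Cl2, 0 °C; solution used at once
Reagents that add atoms: none
Why: Dess–Martin oxidation under buffered, non-aqueous conditions should give the β,γ-unsaturated aldehyde without migration of the double bond into conjugation.

Step 5
Reactants: 4 (3R,4S)-3-allyl-4-(tert-butyldimethylsilyloxy)-3-methyl-1-(trimethylsilyloxy)cyclopent-1-ene; 6 3-methylbut-3-enal
Product: 9 (2S,3R,4S)-3-allyl-4-(tert-butyldimethylsilyloxy)-2-[(1S)-1-hydroxy-3-methylbut-3-en-1-yl]-3-methylcyclopentan-1-one, via lithium enolate 7 (not isolated), via dicyclohexylboron enolate 8 (not isolated)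
Conditions: MeLi, THF, 0 °C; (c-C6H11)2BCl, −78 °C; then 6, −78 → −20 °C; H2O2, MeOH, pH 7 buffer, 0 °C
Reagents that add atoms: none
Why: Boron-mediated aldol addition, in which the regio-defined (E)-enolate reacts through a closed six-membered chair transition state to give the anti aldol and the aldehyde approaches the enolate face on the methyl side (away from allyl and silyloxy), should set C2 (S) and the carbinol carbon (S).

Step 6
Reactants: 9 (2S,3R,4S)-3-allyl-4-(tert-butyldimethylsilyloxy)-2-[(1S)-1-hydroxy-3-methylbut-3-en-1-yl]-3-methylcyclopentan-1-one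
Product: 10 (3S,3aR,8S,8aS)-3-(tert-butyldimethylsilyloxy)-8-hydroxy-3a,6-dimethyl-3,3a,4,7,8,8a-hexahydroazulen-1(2H)-one
Conditions: second-generation Grubbs catalyst (5 mol %), 1,4-benzoquinone (10 mol %), CH2Cl2 (2 mM), 40 °C
Reagents that add atoms: none
Why: Ring-closing olefin metathesis: the ruthenium alkylidene loads onto the monosubstituted allyl alkene, then reacts intramolecularly with the 1,1-disubstituted alkene of the side chain by [2+2] cycloaddition and cycloreversion through a ruthenacyclobutane, and ethene leaves the open system. The closest known reaction type is the ring-closing metathesis of an allyl and a 2-methylallyl arm on a five-membered ring to a trisubstituted cycloheptene, a standard entry to hydroazulene sesquiterpene skeletons. Ring B is closed by forming the methyl-bearing C=CH double bond across the trans-vicinal arms of ring A, which gives the trans-fused bicyclo[5.3.0]decene with the complete carbon framework except the isopropyl group. No stereocenter is created, the four existing ones are untouched under the neutral conditions, and the ring size enforces the cis ring olefin. The step needs cyclisation in preference to oligomerisation and no migration of the new double bond; high dilution, the vicinal placement of the two arms and 1,4-benzoquinone (suppression of ruthenium hydride isomerisation) should secure this, while ketone, free secondary alcohol and silyl ether are inert to the catalyst.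

Step 7
Reactants: 10 (3S,3aR,8S,8aS)-3-(tert-butyldimethylsilyloxy)-8-hydroxy-3a,6-dimethyl-3,3a,4,7,8,8a-hexahydroazulen-1(2H)-one
Product: 11 (1R,3S,3aR,8S,8aS)-3-(tert-butyldimethylsilyloxy)-3a,6-dimethyl-1-(propan-2-yl)-1,2,3,3a,4,7,8,8a-octahydroazulene-1,8-diol
Conditions: i-PrMgCl, LaCl3·2LiCl, THF, −20 → 0 °C; aq NH4Cl
Reagents that add atoms: isopropylmagnesium chloride (CC(C)[Mg]Cl)
Why: LaCl3·2LiCl-promoted Grignard 1,2-addition (enolisation and β-hydride reduction suppressed) should deliver isopropyl to the ketone face anti to the angular methyl group and to the ring-B bond on the adjacent ring-fusion carbon, giving the (1R) tertiary alcohol.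

Step 8
Reactants: 11 (1R,3S,3aR,8S,8aS)-3-(tert-butyldimethylsilyloxy)-3a,6-dimethyl-1-(propan-2-yl)-1,2,3,3a,4,7,8,8a-octahydroazulene-1,8-diol; 12 4-methoxybenzoyl chloride
Product: 13 (1S,3R,3aS,4S,8aR)-1-(tert-butyldimethylsilyloxy)-3-hydroxy-6,8a-dimethyl-3-(propan-2-yl)-1,2,3,3a,4,5,8,8a-octahydroazulen-4-yl 4-methoxybenzoate
Conditions: Et3N, DMAP, CH2Cl2, 0 → 25 °C
Reagents that add atoms: none
Why: DMAP-catalysed acylation (nucleophilic acyl substitution) should esterify only the secondary C8 hydroxyl of 11, the tertiary hydroxyl being too hindered to react.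

Step 9
Reactants: 13 (1S,3R,3aS,4S,8aR)-1-(tert-butyldimethylsilyloxy)-3-hydroxy-6,8a-dimethyl-3-(propan-2-yl)-1,2,3,3a,4,5,8,8a-octahydroazulen-4-yl 4-methoxybenzoate
Product: 14 (1S,3R,3aS,4S,8aR)-1,3-dihydroxy-6,8a-dimethyl-3-(propan-2-yl)-1,2,3,3a,4,5,8,8a-octahydroazulen-4-yl 4-methoxybenzoate
Conditions: HF·pyridine, pyridine, THF, 0 → 25 °C
Reagents that add atoms: none
Why: Fluoride-induced cleavage of the silyl ether under buffered conditions should free the C1 hydroxyl without acyl migration or dehydration of the tertiary alcohol.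

Step 10
Reactants: 14 (1S,3R,3aS,4S,8aR)-1,3-dihydroxy-6,8a-dimethyl-3-(propan-2-yl)-1,2,3,3a,4,5,8,8a-octahydroazulen-4-yl 4-methoxybenzoate
Product: 15 (1S,3R,3aS,4S,8aR)-1-acetoxy-3-hydroxy-6,8a-dimethyl-3-(propan-2-yl)-1,2,3,3a,4,5,8,8a-octahydroazulen-4-yl 4-methoxybenzoate
Conditions: Ac2O, DMAP, pyridine, CH2Cl2, 25 °C
Reagents that add atoms: acetic anhydride (CC(=O)OC(C)=O)
Why: DMAP-catalysed acetylation should acylate the secondary C1 hydroxyl selectively over the tertiary C3 hydroxyl and complete the target.

**Compound list**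

1 | (S)-4-(tert-butyldimethylsilyloxy)cyclopent-2-en-1-one | O=C1C=C[C@@H](O[Si](C)(C)C(C)(C)C)C1 | starting material
2 | (3S,4S)-3-allyl-4-(tert-butyldimethylsilyloxy)-1-(trimethylsilyloxy)cyclopent-1-ene | C[Si](C)(C)OC1=C[C@H](CC=C)[C@@H](O[Si](C)(C)C(C)(C)C)C1 | intermediate
3 | (S)-3-allyl-4-(tert-butyldimethylsilyloxy)cyclopent-2-en-1-one | O=C1C=C(CC=C)[C@@H](O[Si](C)(C)C(C)(C)C)C1 | intermediate
4 | (3R,4S)-3-allyl-4-(tert-butyldimethylsilyloxy)-3-methyl-1-(trimethylsilyloxy)cyclopent-1-ene | C[Si](C)(C)OC1=C[C@@](C)(CC=C)[C@@H](O[Si](C)(C)C(C)(C)C)C1 | intermediate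
5 | 3-methylbut-3-en-1-ol | C=C(C)CCO | starting material
6 | 3-methylbut-3-enal | C=C(C)CC=O | intermediate
7 | lithium (3R,4S)-3-allyl-4-(tert-butyldimethylsilyloxy)-3-methylcyclopent-1-en-1-olate | [Li]OC1=C[C@@](C)(CC=C)[C@@H](O[Si](C)(C)C(C)(C)C)C1 | intermediate
8 | dicyclohexyl{[(3R,4S)-3-allyl-4-(tert-butyldimethylsilyloxy)-3-methylcyclopent-1-en-1-yl]oxy}borane | C1CCC(CC1)B(C2CCCCC2)OC3=C[C@@](C)(CC=C)[C@@H](O[Si](C)(C)C(C)(C)C)C3 | intermediate
9 | (2S,3R,4S)-3-allyl-4-(tert-butyldimethylsilyloxy)-2-[(1S)-1-hydroxy-3-methylbut-3-en-1-yl]-3-methylcyclopentan-1-one | O=C1[C@H]([C@@H](O)CC(C)=C)[C@@](C)(CC=C)[C@@H](O[Si](C)(C)C(C)(C)C)C1 | intermediate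
10 | (3S,3aR,8S,8aS)-3-(tert-butyldimethylsilyloxy)-8-hydroxy-3a,6-dimethyl-3,3a,4,7,8,8a-hexahydroazulen-1(2H)-one | O[C@H]1CC(C)=CC[C@@]2(C)[C@@H](O[Si](C)(C)C(C)(C)C)CC(=O)[C@H]12 | intermediate
11 | (1R,3S,3aR,8S,8aS)-3-(tert-butyldimethylsilyloxy)-3a,6-dimethyl-1-(propan-2-yl)-1,2,3,3a,4,7,8,8a-octahydroazulene-1,8-diol | O[C@H]1CC(C)=CC[C@@]2(C)[C@@H](O[Si](C)(C)C(C)(C)C)C[C@@](O)(C(C)C)[C@H]12 | intermediate
12 | 4-methoxybenzoyl chloride | COc1ccc(C(Cl)=O)cc1 | starting material
13 | (1S,3R,3aS,4S,8aR)-1-(tert-butyldimethylsilyloxy)-3-hydroxy-6,8a-dimethyl-3-(propan-2-yl)-1,2,3,3a,4,5,8,8a-octahydroazulen-4-yl 4-methoxybenzoate | COc1ccc(C(=O)O[C@H]2CC(C)=CC[C@@]3(C)[C@@H](O[Si](C)(C)C(C)(C)C)C[C@@](O)(C(C)C)[C@H]23)cc1 | intermediate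
14 | (1S,3R,3aS,4S,8aR)-1,3-dihydroxy-6,8a-dimethyl-3-(propan-2-yl)-1,2,3,3a,4,5,8,8a-octahydroazulen-4-yl 4-methoxybenzoate | COc1ccc(C(=O)O[C@H]2CC(C)=CC[C@@]3(C)[C@@H](O)C[C@@](O)(C(C)C)[C@H]23)cc1 | intermediate
15 | (1S,3R,3aS,4S,8aR)-1-acetoxy-3-hydroxy-6,8a-dimethyl-3-(propan-2-yl)-1,2,3,3a,4,5,8,8a-octahydroazulen-4-yl 4-methoxybenzoate (CNP0171090.1) | COc1ccc(C(=O)O[C@H]2CC(C)=CC[C@@]3(C)[C@@H](OC(C)=O)C[C@@](O)(C(C)C)[C@H]23)cc1 | target

Total step count: 10
Longest linear sequence: 9 steps (steps 1, 2, 3, 5, 6, 7, 8, 9, 10 from compound 1)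

**Steps most likely to fail**

Step 5 (aldol addition). The carbon–carbon bond formation may proceed with incomplete anti selectivity, and proton transfer from the acidic β,γ-unsaturated aldehyde to the hindered enolate may compete, so that the side-chain carbinol is obtained as a mixture of epimers. The fallback corrects the carbinol after the fact by oxidation and hydroxyl-directed reduction instead of relying on the aldol event. The mixture is taken through steps 6 and 7 unchanged. Setting out from 11 (together with its C8 epimer), Dess–Martin oxidation of the secondary alcohol (the tertiary one is inert) should give the β-hydroxy ketone (1S,3R,3aR,8aR)-1-(tert-butyldimethylsilyloxy)-3-hydroxy-6,8a-dimethyl-3-(propan-2-yl)-1,2,3,3a,8,8a-hexahydroazulen-4(5H)-one F1. Saksena–Evans reduction (Me4NBH(OAc)3, MeCN/AcOH, −20 °C) should then deliver hydride intramolecularly from the boron bound to the tertiary oxygen, that is to the ketone face syn to that oxygen. Both epimers should thus converge on 11, where the route is rejoined.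

Step 7 (isopropyl addition). Facial selectivity on the bicyclic ketone may be poor, or enolisation toward C2 may be followed by loss of the β-silyloxy group, or the magnesium alkoxide may open ring B by retro-aldol cleavage. The fallback forms the tertiary carbinol before ring closure, on the flexible monocycle under chelation control. Setting out from 9, i-PrMgCl/LaCl3·2LiCl (THF, −20 °C) should add to the chelate between the ketone and the β-alkoxide from the face anti to the side chain and give (1R,2S,3R,4S)-3-allyl-4-(tert-butyldimethylsilyloxy)-2-[(1S)-1-hydroxy-3-methylbut-3-en-1-yl]-3-methyl-1-(propan-2-yl)cyclopentan-1-ol F2. Ring-closing metathesis of F2 (second-generation Grubbs catalyst, CH2Cl2, 40 °C, high dilution) should then close ring B and rejoin the route at 11.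

Step 3 (conjugate methylation). 1,4-Addition at the β,β-disubstituted carbon next to the silyloxy-bearing centre may be slow, so that 1,2-addition and γ-deprotonation take over. The fallback introduces the methyl group as a cyclopropane methylene and unveils it reductively. Setting out from 3, Corey–Chaykovsky cyclopropanation with dimethylsulfoxonium methylide (trimethylsulfoxonium iodide, NaH, DMSO, 25 °C), whose small nucleophile should attack the β-carbon anti to the silyloxy group, gives (1R,4S,5S)-5-allyl-4-(tert-butyldimethylsilyloxy)bicyclo[3.1.0]hexan-2-one F3. Dissolving-metal reduction (Li, NH3, THF, t-BuOH 1 equiv, −78 °C) should cleave the cyclopropane bond that overlaps with the carbonyl π system (the bond from the α-carbon to the methylene carbon). This gives the lithium enolate 7 with the new methyl group on the quaternary carbon, and silylation (TMSCl, Et3N) returns 4, where the route is rejoined.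

**Further compounds**

F1 | step 5 | (1S,3R,3aR,8aR)-1-(tert-butyldimethylsilyloxy)-3-hydroxy-6,8a-dimethyl-3-(propan-2-yl)-1,2,3,3a,8,8a-hexahydroazulen-4(5H)-one | O=C1CC(C)=CC[C@@]2(C)[C@@H](O[Si](C)(C)C(C)(C)C)C[C@@](O)(C(C)C)[C@H]12
F2 | step 7 | (1R,2S,3R,4S)-3-allyl-4-(tert-butyldimethylsilyloxy)-2-[(1S)-1-hydroxy-3-methylbut-3-en-1-yl]-3-methyl-1-(propan-2-yl)cyclopentan-1-ol | C=C(C)C[C@H](O)[C@@H]1[C@@](C)(CC=C)[C@@H](O[Si](C)(C)C(C)(C)C)C[C@@]1(O)C(C)C
F3 | step 3 | (1R,4S,5S)-5-allyl-4-(tert-butyldimethylsilyloxy)bicyclo[3.1.0]hexan-2-one | O=C1[C@@H]2C[C@]2(CC=C)[C@@H](O[Si](C)(C)C(C)(C)C)C1
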